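**Retrosynthetic overview**
1. Target 13 ⇐ 12 by hydrogenolysis of the two aryl benzyl ethers (last step, neutral conditions).
2. 12 ⇐ C4–C5 bond by a visible-light nickel/iridium decarboxylative C(sp3)–C(sp3) coupling of lactone 10 (opened to its carboxylate, which loses CO2 and frees the C7 hydroxyl) with bromide 7 (already carrying the C2 acetate).
3. 7 ⇐ oxetane 6 (acetyl bromide opening) ⇐ chlorohydrin 4 ⇐ aryl Grignard from 1 + (S)-epichlorohydrin 2 (source of C2).
4. 10 ⇐ (R)-5-oxotetrahydrofuran-2-carboxylic acid 8 (source of C7) + pentylmagnesium bromide.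
5. Rings: no ring is formed that stays; the arene is bought, the oxetane is made in step 2 and opened in step 3, and the bought γ-lactone is opened in step 5.

Assumption: chain atoms are numbered as in the tridecane name of the target (C1 = ArCH2, C2 = CHOAc, C7 = CHOH, C8 = C=O); 1, 2 and 8 are bought, 8 being the commercial lactone acid obtained from D-glutamic acid.

**Route**

Step 1
Reactants: 1 1,3-bis(benzyloxy)-5-bromobenzene; 2 (S)-epichlorohydrin
Product: 4 (S)-1-[3,5-bis(benzyloxy)phenyl]-3-chloropropan-2-ol, via arylmagnesium bromide 3 (not isolated)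
Conditions: Mg, THF, 40 °C; CuI (10 mol%), then 2, −40 → 0 °C; dilute aq HCl work-up
Reagents that add atoms: none
Why: Copper-catalysed Grignard opening of the epoxide at its unsubstituted carbon (SN2) breaks no bond at the carbinol carbon, so C2 is carried over unchanged from bought 2.

Step 2
Reactants: 4 (S)-1-[3,5-bis(benzyloxy)phenyl]-3-chloropropan-2-ol
Product: 6 (S)-2-[3,5-bis(benzyloxy)benzyl]oxetane, via epoxide 5 (not isolated)
Conditions: Me3S(O)I (3 equiv), KOtBu (4 equiv), tBuOH, 50 °C, 48 h
Reagents that add atoms: trimethylsulfoxonium iodide, C[S+](C)(C)=O.[I-]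
Why: Base closes the chlorohydrin to the epoxide, dimethylsulfoxonium methylide opens it at the CH2 terminus and the γ-alkoxide displaces dimethyl sulfoxide (Corey–Chaykovsky-type ring expansion of an epoxide to an oxetane), all without touching the stereocentre.

Step 3
Reactants: 6 (S)-2-[3,5-bis(benzyloxy)benzyl]oxetane
Product: 7 (S)-1-[3,5-bis(benzyloxy)phenyl]-4-bromobutan-2-yl acetate
Conditions: AcBr (1.3 equiv), Bu4NBr (10 mol%), CH2Cl2, −20 °C → rt
Reagents that add atoms: acetyl bromide, CC(=O)Br
Why: Acylative ether cleavage: O-acylation of the strained ether gives an acyloxetanium ion that bromide opens by SN2 at the primary carbon, placing the acetate on C2 with retention and the bromide on C4 in an addition with no co-product.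

Step 4
Reactants: 8 (R)-5-oxotetrahydrofuran-2-carboxylic acid
Product: 10 (R)-5-hexanoyldihydrofuran-2(3H)-one, via acid chloride 9 (not isolated)
Conditions: (COCl)2, cat. DMF, CH2Cl2, 0 °C → rt, evaporate; n-C5H11MgBr (1.0 equiv, slow addition), Fe(acac)3 (3 mol%), THF, −78 °C
Reagents that add atoms: pentylmagnesium bromide, CCCCC[Mg]Br
Why: Iron-catalysed acylation of a Grignard reagent by an acid chloride is much faster at −78 °C than addition to the lactone or to the new ketone, and the base-free, cold conditions leave the bought C7 stereocentre intact.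

Step 5
Reactants: 10 (R)-5-hexanoyldihydrofuran-2(3H)-one; 7 (S)-1-[3,5-bis(benzyloxy)phenyl]-4-bromobutan-2-yl acetate
Product: 12 (2R,7R)-1-[3,5-bis(benzyloxy)phenyl]-7-hydroxy-8-oxotridecan-2-yl acetate, via potassium carboxylate 11 (not isolated)
Conditions: 10 (1.5 equiv), aq KOH (0.98 equiv per 10), MeCN/H2O, 0 °C, 30 min; then 7 (1.0 equiv), [Ir(dF(CF3)ppy)2(dtbbpy)]PF6 (2 mol%), NiCl2·glyme (10 mol%), 4,4′-dimethoxy-2,2′-bipyridine (10 mol%), degassed MeCN, 450 nm LEDs, rt
Reagents that add atoms: none
Why: Proposed new method: ring-opening decarboxylative C(sp3)–C(sp3) coupling of a γ-lactone, in which hydroxide opens 10 to carboxylate 11, the excited iridium photocatalyst oxidises the carboxylate, loss of CO2 gives the primary C5 radical with the C7 hydroxyl already free, the reduced photocatalyst returns monovalent nickel to zerovalent nickel, which adds bromide 7, and the alkylnickel captures the radical so that trivalent nickel reductively eliminates the C4–C5 bond; cross-selectivity rests on the two partners being activated by different events (oxidation versus oxidative addition), both stereocentres lie two bonds from the reacting carbons and are not touched, and the pre-formed carboxylate makes added carbonate base unnecessary, which protects the α-ketol from enolisation; the closest known reaction type is the nickel/photoredox decarboxylative alkylation of carboxylic acids with alkyl bromides, which has not been shown for lactone-derived, unprotected γ-hydroxy-δ-keto carboxylates.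

Step 6
Reactants: 12 (2R,7R)-1-[3,5-bis(benzyloxy)phenyl]-7-hydroxy-8-oxotridecan-2-yl acetate
Product: 13 (2R,7R)-1-(3,5-dihydroxyphenyl)-7-hydroxy-8-oxotridecan-2-yl acetate
Conditions: H2 (1 atm), 10% Pd/C, EtOAc, rt
Reagents that add atoms: none
Why: Hydrogenolysis of the two aryl benzyl ethers is neutral, and the aliphatic ketone, the non-benzylic secondary acetate and the α-ketol are inert to it, so both stereocentres reach the target unchanged.

**Compound list**
1 | 1,3-bis(benzyloxy)-5-bromobenzene | Brc1cc(OCc2ccccc2)cc(OCc2ccccc2)c1 | starting material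
2 | (S)-epichlorohydrin | ClC[C@@H]1CO1 | starting material
3 | [3,5-bis(benzyloxy)phenyl]magnesium bromide | Br[Mg]c1cc(OCc2ccccc2)cc(OCc2ccccc2)c1 | intermediate
4 | (S)-1-[3,5-bis(benzyloxy)phenyl]-3-chloropropan-2-ol | ClC[C@@H](O)Cc1cc(OCc2ccccc2)cc(OCc2ccccc2)c1 | intermediate
5 | (S)-2-[3,5-bis(benzyloxy)benzyl]oxirane | C(c1cc(OCc2ccccc2)cc(OCc2ccccc2)c1)[C@H]1CO1 | intermediate
6 | (S)-2-[3,5-bis(benzyloxy)benzyl]oxetane | C(c1cc(OCc2ccccc2)cc(OCc2ccccc2)c1)[C@H]1CCO1 | intermediate
7 | (S)-1-[3,5-bis(benzyloxy)phenyl]-4-bromobutan-2-yl acetate | BrCC[C@@H](OC(C)=O)Cc1cc(OCc2ccccc2)cc(OCc2ccccc2)c1 | intermediate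
8 | (R)-5-oxotetrahydrofuran-2-carboxylic acid | OC(=O)[C@H]1CCC(=O)O1 | starting material
9 | (R)-5-oxotetrahydrofuran-2-carbonyl chloride | ClC(=O)[C@H]1CCC(=O)O1 | intermediate
10 | (R)-5-hexanoyldihydrofuran-2(3H)-one | CCCCCC(=O)[C@H]1CCC(=O)O1 | intermediate
11 | potassium (R)-4-hydroxy-5-oxodecanoate | CCCCCC(=O)[C@H](O)CCC(=O)[O-].[K+] | intermediate
12 | (2R,7R)-1-[3,5-bis(benzyloxy)phenyl]-7-hydroxy-8-oxotridecan-2-yl acetate | CCCCCC(=O)[C@H](O)CCCC[C@H](Cc1cc(OCc2ccccc2)cc(OCc2ccccc2)c1)OC(C)=O | intermediate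
13 | (2R,7R)-1-(3,5-dihydroxyphenyl)-7-hydroxy-8-oxotridecan-2-yl acetate | CCCCCC(=O)[C@H](O)CCCC[C@H](Cc1cc(O)cc(O)c1)OC(C)=O | target

**Step count and risks**
Total step count: 6. Longest linear sequence: 5 steps (1, 2, 3, 5, 6); step 4 is the one-step side branch.

Steps most likely to fail:

1. Step 5 (the proposed new coupling). Risks are O-alkylation of carboxylate 11 by bromide 7 to the ester, slow oxidation of an unactivated primary carboxylate, and partial epimerisation at C7 during the hydroxide opening. The fallback uses known chemistry, a nickel-catalysed decarboxylative Negishi-type alkyl–alkyl coupling of a redox-active ester; it sets out from 10 and 7 and comes back to the route at 12. Lactone 10 is opened with KOH to 11 as in step 5, and TBSCl/imidazole in DMF gives tert-butyldimethylsilyl (R)-4-[(tert-butyldimethylsilyl)oxy]-5-oxodecanoate F1. Its labile silyl ester is cleaved with AcOH/THF/H2O to (R)-4-[(tert-butyldimethylsilyl)oxy]-5-oxodecanoic acid F2. N-Hydroxyphthalimide and N,N′-diisopropylcarbodiimide convert this into 1,3-dioxoisoindolin-2-yl (R)-4-[(tert-butyldimethylsilyl)oxy]-5-oxodecanoate F3. Bromide 7 is converted with zinc dust and LiCl in THF into {(S)-3-acetoxy-4-[3,5-bis(benzyloxy)phenyl]butyl}zinc bromide F4. F3 and F4 are coupled with NiCl2·glyme and 2,2′-bipyridine in THF/DMF at rt (dilute aq HCl work-up) to (2R,7R)-1-[3,5-bis(benzyloxy)phenyl]-7-[(tert-butyldimethylsilyl)oxy]-8-oxotridecan-2-yl acetate F5. HF·pyridine in THF then removes the silyl group to give 12.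

2. Step 4. Risks are over-addition of the Grignard reagent, attack on the lactone, and enolisation of the α-acyloxy ketone at C7. The fallback sets out from 8 and comes back at 10. Ethanethiol, N,N′-dicyclohexylcarbodiimide and DMAP in CH2Cl2 give S-ethyl (R)-5-oxotetrahydrofuran-2-carbothioate F6. A Fukuyama coupling with pentylzinc iodide and PdCl2(PPh3)2 in toluene at rt then gives 10 under neutral conditions that leave the lactone and the stereocentre alone.

3. Step 3. Risks are bromide attack at the secondary carbon of the acyloxetanium ion and side reactions of the electron-rich ring with the acylating agent. The fallback builds C4 from the epoxide instead of the oxetane; it sets out from 4 (so it also replaces step 2) and comes back at 7. Aqueous NaOH closes 4 to epoxide 5, which is isolated. CuI-catalysed opening with (isopropoxydimethylsilyl)methylmagnesium chloride gives (S)-1-[3,5-bis(benzyloxy)phenyl]-4-[dimethyl(propan-2-yloxy)silyl]butan-2-ol F7. Tamao oxidation (H2O2, KF, KHCO3, THF/MeOH) gives (S)-4-[3,5-bis(benzyloxy)phenyl]butane-1,3-diol F8. MeC(OMe)3 with cat. PPTS gives the cyclic orthoacetate (4S)-4-[3,5-bis(benzyloxy)benzyl]-2-methoxy-2-methyl-1,3-dioxane F9. AcBr converts F9 into a 1,3-dioxan-2-ylium ion that bromide opens at the primary carbon, giving 7.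

**Further compounds**
F1 | step 5 | tert-butyldimethylsilyl (R)-4-[(tert-butyldimethylsilyl)oxy]-5-oxodecanoate | CCCCCC(=O)[C@H](O[Si](C)(C)C(C)(C)C)CCC(=O)O[Si](C)(C)C(C)(C)C
F2 | step 5 | (R)-4-[(tert-butyldimethylsilyl)oxy]-5-oxodecanoic acid | CCCCCC(=O)[C@H](O[Si](C)(C)C(C)(C)C)CCC(=O)O
F3 | step 5 | 1,3-dioxoisoindolin-2-yl (R)-4-[(tert-butyldimethylsilyl)oxy]-5-oxodecanoate | CCCCCC(=O)[C@H](O[Si](C)(C)C(C)(C)C)CCC(=O)ON1C(=O)c2ccccc2C1=O
F4 | step 5 | {(S)-3-acetoxy-4-[3,5-bis(benzyloxy)phenyl]butyl}zinc bromide | Br[Zn]CC[C@@H](OC(C)=O)Cc1cc(OCc2ccccc2)cc(OCc2ccccc2)c1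
F5 | step 5 | (2R,7R)-1-[3,5-bis(benzyloxy)phenyl]-7-[(tert-butyldimethylsilyl)oxy]-8-oxotridecan-2-yl acetate | CCCCCC(=O)[C@H](O[Si](C)(C)C(C)(C)C)CCCC[C@H](Cc1cc(OCc2ccccc2)cc(OCc2ccccc2)c1)OC(C)=O
F6 | step 4 | S-ethyl (R)-5-oxotetrahydrofuran-2-carbothioate | CCSC(=O)[C@H]1CCC(=O)O1
F7 | step 3 | (S)-1-[3,5-bis(benzyloxy)phenyl]-4-[dimethyl(propan-2-yloxy)silyl]butan-2-ol | CC(C)O[Si](C)(C)CC[C@@H](O)Cc1cc(OCc2ccccc2)cc(OCc2ccccc2)c1
F8 | step 3 | (S)-4-[3,5-bis(benzyloxy)phenyl]butane-1,3-diol | OCC[C@@H](O)Cc1cc(OCc2ccccc2)cc(OCc2ccccc2)c1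
F9 | step 3 | (4S)-4-[3,5-bis(benzyloxy)benzyl]-2-methoxy-2-methyl-1,3-dioxane | COC1(C)OCC[C@H](Cc2cc(OCc3ccccc3)cc(OCc3ccccc3)c2)O1
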